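The numbers in the tables stem from a simulated flask for an exercise; scatter was added.

Early times first, since you asked for a quick number: the south run is this very flask, followed up to 12.0 min.

- south: substrate 20 mM; gas phase 8.2 mM (held); catalyst 1 mM; the very flask that is asked about, followed so far
- flask: substrate 20 mM; gas phase 8.2 mM (held); catalyst 1.0 mM; time 25 min

south run (percent of the substrate charged): time / min: target / % = 2.50: 6.5; 5.00: 11.1; 8.00: 16.7; 10.0: 18.0; 12.0: 20.0

(readings scatter by 1 percentage point)

- at the start none of the gas phase is in solution

- how much target there is at 25 min, in percent of the substrate charged
- concentration of dissolved gas in solution at 25 min, in percent of saturation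

1. We go to logarithms. Between the first two readings the target fraction climbs 0.772 decades per decade of time. From the second reading to the last it climbs 0.673. This is the bend exponent: decades of target fraction gained per decade of time. A straight line from zero has 1, a plateau 0.

2. The exponent sank by 0.0990. One more such drop gives 0.573 for the stretch to 25 min. So we carry the last reading forward and estimate 30.5% target at 25 min. That drop is a reading, with scatter 1 percentage point on each point, so our number is rough.

3. A lag in gas uptake shows as an early exponent above 1, and our reading is 0.772. So we read no lag, and we expect dissolved gas close to saturation.

4. Your hunch, the forecast, says 97% of saturation and 28% target, the target on this ground: “the catalyst is dying or the product is inhibiting”. Our target figure is higher.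

The flask gives 29.9% target and 98.9% of saturation, so the forecast held on both.

    gas phase ⇌ dissolved gas, rate k1*(csat - [dissolved gas]) (kL = 0.0540 s⁻¹)
    substrate + dissolved gas + catalyst → catalyst + target (k = 62.0 L² mol⁻² s⁻¹)
    target + catalyst ⇌ isomer of the product + catalyst, rate k3*[catalyst]*[target] forward; the back reaction follows from the equilibrium constant (K = 1.60, k = 1.10 L mol⁻¹ s⁻¹)

In the flask, the forward, pseudo-first-order half-life of target passing into isomer of the product is 11 min, shorter than the 25 min asked. At 25 min the flask holds 22.5% isomer of the product beside 29.9% target, with catalyst at 100%. The bend exponent, 0.673 in the readings, is 0.450 in the flask from 12.5 min to 25 min. In the flask left until 1.5 h it is 0.177 from 25 min on, ending at 37.5% target and 55.8% isomer of the product.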